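**Plan**

- Retrosynthesis: the two 4-hydroxybenzoate ester C–O bonds are cut first, then the side-chain C=C bond (Wittig at a C5 aldehyde), then C3–C3a and O1–C7a of the dihydrofuran ring together.
- Enabling feature: C3a and C7a are neighbouring carbons of ring A and can both be electrophiles (the C–I and C–OTf bonds of a 5-iodovanillin derivative). C3–C2–O1 is the enolate carbon, carbinol carbon and alkoxide oxygen of a 3-aryl-3-hydroxypropanoate.
- Forward: the ring A iodo triflate (two steps) and the ring B hydroxy ester (three steps) are joined in a one-pot palladium-catalysed C-arylation/O-arylation that closes the only new ring. The C5 acetal is then grown into the (E)-allylic alcohol, both primary alcohols are acylated and three silyl groups are removed.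
- Stereochemistry: C2 comes from Noyori hydrogenation of a β-keto ester and is not touched again. C3 is set trans to the C2 aryl group by thermodynamic equilibration of the α-aryl ester during the annulation. The E alkene comes from a stabilised Wittig ylide.

Key step: step 6

Remark: the core is numbered as 2,3-dihydro-1-benzofuran (O1, C2, C3, C3a, C4 to C7, C7a); ring A is its benzo ring and ring B the aryl group on C2. The target is the trans (2S,3R) isomer. 5-Iodovanillin, methyl syringate and 4-hydroxybenzoic acid are taken as commercial.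

**Route**

Step 1
Reactants: 1 5-iodovanillin (4-hydroxy-3-iodo-5-methoxybenzaldehyde)
Product: 2 4-formyl-2-iodo-6-methoxyphenyl trifluoromethanesulfonate
Conditions: Tf2O, pyridine, CH2Cl2, 0 °C → rt
Reagents that add atoms: trifluoromethanesulfonic anhydride, O=S(=O)(OS(=O)(=O)C(F)(F)F)C(F)(F)F
Why: O-Triflation (sulfonylation) of the phenol with Tf2O and pyridine should be clean because the aldehyde and the aryl iodide are inert to the electrophilic anhydride.

Step 2
Reactants: 2 4-formyl-2-iodo-6-methoxyphenyl trifluoromethanesulfonate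
Product: 3 4-(1,3-dioxolan-2-yl)-2-iodo-6-methoxyphenyl trifluoromethanesulfonate
Conditions: HOCH2CH2OH, p-TsOH (cat.), toluene, reflux, Dean–Stark trap
Reagents that add atoms: ethylene glycol, OCCO
Why: Acid-catalysed acetalisation with azeotropic removal of water, placed after the triflation so that no free para-phenol is present to make the dioxolane labile, masks the aldehyde against the ester enolate of step 6.

Step 3
Reactants: 4 methyl syringate (methyl 4-hydroxy-3,5-dimethoxybenzoate)
Product: 5 methyl 3,5-dimethoxy-4-(triisopropylsilyloxy)benzoate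
Conditions: TIPSCl, imidazole, DMF, 50 °C
Reagents that add atoms: triisopropylsilyl chloride (TIPSCl), CC(C)[Si](Cl)(C(C)C)C(C)C
Why: Silylation of the phenol; the bulky triisopropylsilyl ether, further shielded by the two flanking methoxy groups, is chosen to survive lithium enolates, hydrides and mild acid until the last step.

Step 4
Reactants: 5 methyl 3,5-dimethoxy-4-(triisopropylsilyloxy)benzoate
Product: 6 tert-butyl 3-[3,5-dimethoxy-4-(triisopropylsilyloxy)phenyl]-3-oxopropanoate
Conditions: t-BuOAc, LiN(i-Pr)2 (3 equiv each), THF, −78 °C → 0 °C; aq NH4Cl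
Reagents that add atoms: tert-butyl acetate, CC(=O)OC(C)(C)C
Why: Crossed Claisen condensation: the non-enolisable aryl methyl ester is the only acceptor for the lithium enolate of tert-butyl acetate, and the excess enolate deprotonates the β-keto ester as it forms, which drives the reaction and prevents a second addition.

Step 5
Reactants: 6 tert-butyl 3-[3,5-dimethoxy-4-(triisopropylsilyloxy)phenyl]-3-oxopropanoate
Product: 7 tert-butyl (3S)-3-[3,5-dimethoxy-4-(triisopropylsilyloxy)phenyl]-3-hydroxypropanoate
Conditions: H2 (50 atm), RuCl2[(R)-BINAP] (1 mol %), MeOH, 50 °C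
Reagents that add atoms: none
Why: Noyori asymmetric hydrogenation of a β-keto ester: hydride is delivered within the ester-chelated ruthenium complex and the (R)-BINAP ligand selects the ketone face that gives the S carbinol in 3-aryl-3-oxopropanoates (the same facial sense that gives (R)-3-hydroxybutanoate from acetoacetate, the descriptor changing because aryl outranks CH2CO2R).

Step 6
Reactants: 7 tert-butyl (3S)-3-[3,5-dimethoxy-4-(triisopropylsilyloxy)phenyl]-3-hydroxypropanoate; 3 4-(1,3-dioxolan-2-yl)-2-iodo-6-methoxyphenyl trifluoromethanesulfonate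
Product: 10 tert-butyl (2S,3S)-2-[3,5-dimethoxy-4-(triisopropylsilyloxy)phenyl]-5-(1,3-dioxolan-2-yl)-7-methoxy-2,3-dihydro-1-benzofuran-3-carboxylate (2,3-trans), via dilithium dianion 8 (not isolated), via open-chain lithium alkoxide 9 (not isolated)
Conditions: 7 (1.1 equiv), LiNCy2 (2.25 equiv, from n-BuLi and Cy2NH), THF/toluene, −78 → 0 °C; then 3 (1.0 equiv), Pd2(dba)3 (2.5 mol %), t-BuXPhos (2-di-tert-butylphosphino-2',4',6'-triisopropylbiphenyl, 6 mol %), rt then 70 °C; aq NH4Cl
Reagents that add atoms: none
Why: Proposed new method: zerovalent palladium should insert into the C–I bond of 3 long before the doubly flanked C–OTf bond, the enolate carbon of dianion 8 then transmetallates and C–C reductive elimination forms C3–C3a (alkoxide 9), after which a second oxidative addition at C–OTf, exchange of triflate on divalent palladium for the internal alkoxide and C–O reductive elimination form O1–C7a. No annulation of a β-hydroxy ester dianion with an ortho-dielectrophile is known; the closest known reaction types are the palladium-catalysed α-arylation of lithium enolates of tert-butyl esters, the palladium-catalysed intramolecular etherification of aryl (pseudo)halides by secondary alcohols, the domino C-arylation/O-arylation of β-keto esters with ortho-dihaloarenes to benzofurans and, for the carbon-selective reactivity of the dianion, the Fráter–Seebach alkylation. The dihydrofuran ring closes by C–O reductive elimination from a six-membered oxapalladacycle, formally a 5-exo attack of the alkoxide oxygen on C7a. C2 is not a new centre: it comes from 7 and is kept because neither its C–O nor its C–H bond is broken, the bulky ligand being chosen so that reductive elimination outruns β-hydride elimination of the palladium alkoxide. The new centre C3 is α to the ester and to ring A and therefore epimerisable both in 9 and in 10 by the small excess of basic dianion, so that it should settle trans to the C2 aryl group under the thermodynamic control of that resident centre. The step needs C–I before C–OTf and carbon before oxygen, which the reactivity gap between iodide and triflate and the higher nucleophilicity of the enolate carbon secure, while the tert-butyl ester, the lithium counter-ion and the near-stoichiometric base are meant to hold back Claisen, retro-aldol and E1cB ring-opening pathways.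

Step 7
Reactants: 10 the trans dihydrobenzofuran tert-butyl ester bearing the C5 dioxolane
Product: 11 tert-butyl (2S,3S)-2-[3,5-dimethoxy-4-(triisopropylsilyloxy)phenyl]-5-formyl-7-methoxy-2,3-dihydro-1-benzofuran-3-carboxylate
Conditions: PPTS (cat.), acetone/H2O, 50 °C
Reagents that add atoms: water, O
Why: Acid-catalysed hydrolysis (transacetalisation to acetone) of the dioxolane under pyridinium buffering, mild enough to leave the tert-butyl ester, the aryl silyl ether and the benzylic C2–O1 bond intact.

Step 8
Reactants: 11 the C5 aldehyde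
Product: 12 tert-butyl (2S,3S)-2-[3,5-dimethoxy-4-(triisopropylsilyloxy)phenyl]-5-[(E)-3-ethoxy-3-oxoprop-1-enyl]-7-methoxy-2,3-dihydro-1-benzofuran-3-carboxylate
Conditions: Ph3P=CHCO2Et, toluene, 80 °C
Reagents that add atoms: ethyl (triphenylphosphoranylidene)acetate, CCOC(=O)C=P(c1ccccc1)(c1ccccc1)c1ccccc1
Why: Wittig olefination with a stabilised ylide, which is reliably E-selective with aryl aldehydes and too weakly basic to epimerise C3.

Step 9
Reactants: 12 the enoate/tert-butyl diester
Product: 13 (E)-3-[(2S,3R)-2-[3,5-dimethoxy-4-(triisopropylsilyloxy)phenyl]-3-(hydroxymethyl)-7-methoxy-2,3-dihydro-1-benzofuran-5-yl]prop-2-en-1-ol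
Conditions: i-Bu2AlH (6 equiv), CH2Cl2, −78 °C → rt; aq potassium sodium tartrate
Reagents that add atoms: none
Why: Reduction of both esters with the electrophilic hydride i-Bu2AlH, which gives 1,2-reduction of the enoate to the allylic alcohol without touching the C=C bond (the standard conversion of dehydrodiferulate-type diesters into diols); the C3 centre is retained, its descriptor changing to R only because CH2OH ranks differently from the ester.

Step 10
Reactants: 14 4-hydroxybenzoic acid
Product: 16 4-(tert-butyldimethylsilyloxy)benzoic acid, via bis-silylated ester 15 (not isolated)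
Conditions: TBSCl (2.5 equiv), imidazole, DMF, rt; then AcOH/THF/H2O, rt
Reagents that add atoms: tert-butyldimethylsilyl chloride (TBSCl), CC(C)(C)[Si](C)(C)Cl
Why: Exhaustive silylation followed by selective hydrolysis of the silyl ester, which is far more labile to aqueous acid than the aryl silyl ether, gives the phenol-protected acid.

Step 11
Reactants: 13 the silyl-protected diol; 16 4-(tert-butyldimethylsilyloxy)benzoic acid
Product: 17 [(2S,3R)-5-[(E)-3-[4-(tert-butyldimethylsilyloxy)benzoyloxy]prop-1-enyl]-2-[3,5-dimethoxy-4-(triisopropylsilyloxy)phenyl]-7-methoxy-2,3-dihydro-1-benzofuran-3-yl]methyl 4-(tert-butyldimethylsilyloxy)benzoate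
Conditions: 16 (2.4 equiv), DCC, DMAP (cat.), CH2Cl2, 0 °C → rt
Reagents that add atoms: none
Why: Steglich esterification of two primary alcohols through the DMAP-activated O-acylisourea; the neutral carbodiimide conditions avoid ionisation of the electron-rich cinnamyl alcohol.

Step 12
Reactants: 17 the tris-silylated bis(benzoate)
Product: 18 quiquesetinerviusin B, [(2S,3R)-2-(4-hydroxy-3,5-dimethoxyphenyl)-5-[(E)-3-(4-hydroxybenzoyloxy)prop-1-enyl]-7-methoxy-2,3-dihydro-1-benzofuran-3-yl]methyl 4-hydroxybenzoate
Conditions: Bu4NF, AcOH (1:1, 4 equiv), THF, 0 °C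
Reagents that add atoms: none
Why: Fluoride-driven cleavage of the three aryl silyl ethers (Si–F bond formation), buffered with AcOH so that the liberated phenoxides are protonated at once and neither attack the aryl esters nor open the para-hydroxybenzylic C2–O1 bond through a quinone methide.

**Compound list**

1 | 5-iodovanillin (4-hydroxy-3-iodo-5-methoxybenzaldehyde) | COc1cc(C=O)cc(I)c1O | starting material
2 | 4-formyl-2-iodo-6-methoxyphenyl trifluoromethanesulfonate | COc1cc(C=O)cc(I)c1OS(=O)(=O)C(F)(F)F | intermediate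
3 | 4-(1,3-dioxolan-2-yl)-2-iodo-6-methoxyphenyl trifluoromethanesulfonate | COc1cc(C2OCCO2)cc(I)c1OS(=O)(=O)C(F)(F)F | intermediate
4 | methyl syringate (methyl 4-hydroxy-3,5-dimethoxybenzoate) | COC(=O)c1cc(OC)c(O)c(OC)c1 | starting material
5 | methyl 3,5-dimethoxy-4-(triisopropylsilyloxy)benzoate | COC(=O)c1cc(OC)c(O[Si](C(C)C)(C(C)C)C(C)C)c(OC)c1 | intermediate
6 | tert-butyl 3-[3,5-dimethoxy-4-(triisopropylsilyloxy)phenyl]-3-oxopropanoate | COc1cc(C(=O)CC(=O)OC(C)(C)C)cc(OC)c1O[Si](C(C)C)(C(C)C)C(C)C | intermediate
7 | tert-butyl (3S)-3-[3,5-dimethoxy-4-(triisopropylsilyloxy)phenyl]-3-hydroxypropanoate | COc1cc([C@@H](O)CC(=O)OC(C)(C)C)cc(OC)c1O[Si](C(C)C)(C(C)C)C(C)C | intermediate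
8 | dilithium dianion of 7 (alkoxide and ester enolate; not isolated) | [Li+].[Li+].COc1cc([C@@H]([O-])C=C([O-])OC(C)(C)C)cc(OC)c1O[Si](C(C)C)(C(C)C)C(C)C | intermediate
9 | lithium alkoxide of tert-butyl (3S)-2-[5-(1,3-dioxolan-2-yl)-3-methoxy-2-(trifluoromethylsulfonyloxy)phenyl]-3-[3,5-dimethoxy-4-(triisopropylsilyloxy)phenyl]-3-hydroxypropanoate (both epimers at chain C2; not isolated) | [Li+].COc1cc(C2OCCO2)cc(C(C(=O)OC(C)(C)C)[C@H]([O-])c2cc(OC)c(O[Si](C(C)C)(C(C)C)C(C)C)c(OC)c2)c1OS(=O)(=O)C(F)(F)F | intermediate
10 | tert-butyl (2S,3S)-2-[3,5-dimethoxy-4-(triisopropylsilyloxy)phenyl]-5-(1,3-dioxolan-2-yl)-7-methoxy-2,3-dihydro-1-benzofuran-3-carboxylate (trans) | COc1cc([C@H]2Oc3c(OC)cc(C4OCCO4)cc3[C@@H]2C(=O)OC(C)(C)C)cc(OC)c1O[Si](C(C)C)(C(C)C)C(C)C | intermediate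
11 | tert-butyl (2S,3S)-2-[3,5-dimethoxy-4-(triisopropylsilyloxy)phenyl]-5-formyl-7-methoxy-2,3-dihydro-1-benzofuran-3-carboxylate | COc1cc([C@H]2Oc3c(OC)cc(C=O)cc3[C@@H]2C(=O)OC(C)(C)C)cc(OC)c1O[Si](C(C)C)(C(C)C)C(C)C | intermediate
12 | tert-butyl (2S,3S)-2-[3,5-dimethoxy-4-(triisopropylsilyloxy)phenyl]-5-[(E)-3-ethoxy-3-oxoprop-1-enyl]-7-methoxy-2,3-dihydro-1-benzofuran-3-carboxylate | COc1cc([C@H]2Oc3c(OC)cc(/C=C/C(=O)OCC)cc3[C@@H]2C(=O)OC(C)(C)C)cc(OC)c1O[Si](C(C)C)(C(C)C)C(C)C | intermediate
13 | (E)-3-[(2S,3R)-2-[3,5-dimethoxy-4-(triisopropylsilyloxy)phenyl]-3-(hydroxymethyl)-7-methoxy-2,3-dihydro-1-benzofuran-5-yl]prop-2-en-1-ol | COc1cc([C@H]2Oc3c(OC)cc(/C=C/CO)cc3[C@@H]2CO)cc(OC)c1O[Si](C(C)C)(C(C)C)C(C)C | intermediate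
14 | 4-hydroxybenzoic acid | OC(=O)c1ccc(O)cc1 | starting material
15 | tert-butyldimethylsilyl 4-(tert-butyldimethylsilyloxy)benzoate (not isolated) | CC(C)(C)[Si](C)(C)OC(=O)c1ccc(O[Si](C)(C)C(C)(C)C)cc1 | intermediate
16 | 4-(tert-butyldimethylsilyloxy)benzoic acid | CC(C)(C)[Si](C)(C)Oc1ccc(C(=O)O)cc1 | intermediate
17 | [(2S,3R)-5-[(E)-3-[4-(tert-butyldimethylsilyloxy)benzoyloxy]prop-1-enyl]-2-[3,5-dimethoxy-4-(triisopropylsilyloxy)phenyl]-7-methoxy-2,3-dihydro-1-benzofuran-3-yl]methyl 4-(tert-butyldimethylsilyloxy)benzoate | COc1cc([C@H]2Oc3c(OC)cc(/C=C/COC(=O)c4ccc(O[Si](C)(C)C(C)(C)C)cc4)cc3[C@@H]2COC(=O)c2ccc(O[Si](C)(C)C(C)(C)C)cc2)cc(OC)c1O[Si](C(C)C)(C(C)C)C(C)C | intermediate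
18 | quiquesetinerviusin B | COc1cc([C@H]2Oc3c(OC)cc(/C=C/COC(=O)c4ccc(O)cc4)cc3[C@@H]2COC(=O)c2ccc(O)cc2)cc(OC)c1O | target

**Step count**

Total step count: 12.
Longest linear sequence: 9 steps, from methyl syringate 4 (steps 3, 4, 5, 6, 7, 8, 9, 11, 12). The ring A branch (steps 1 and 2) joins at step 6 and the acid branch (step 10) joins at step 11.

**Steps most likely to fail**

Step 6 (the proposed new method). What may go wrong: retro-aldol fragmentation of the dianion or of the C-arylated alkoxide (which would also erode C2), β-hydride elimination at the palladium alkoxide, or transfer of the triflyl group to the alkoxide instead of C–O coupling. The fallback uses known chemistry only: the same two ring bonds are made at the ketone oxidation level and the stereocentres are introduced afterwards. It sets out from β-keto ester 6 and iodo triflate 3. Pd2(dba)3, Xantphos and Cs2CO3 in toluene at 100 °C should effect the domino C-arylation of the 1,3-dicarbonyl carbon at C–I and O-arylation of the enol at C–OTf, the benzofuran synthesis known for β-keto esters and ortho-dihaloarenes. This should give tert-butyl 2-[3,5-dimethoxy-4-(triisopropylsilyloxy)phenyl]-5-(1,3-dioxolan-2-yl)-7-methoxy-1-benzofuran-3-carboxylate F1. Dissolving-metal reduction with Mg in MeOH/THF, the usual way from 2-arylbenzofuran-3-carboxylates to trans-2,3-dihydro esters, should then give the racemic trans ester, that is 10 together with its (2R,3R) enantiomer F2. Preparative HPLC on a chiral stationary phase separates the two, and the route is rejoined at 10. Step 5 is then not needed.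

Step 9. What may go wrong: incomplete reduction of the hindered tert-butyl ester at C3, or Lewis-acid-assisted opening of the benzylic C2–O1 bond when the excess aluminium hydride is warmed. The fallback reduces the two esters separately and sets out from 10. LiAlH4 in THF at 0 °C, applied while the aldehyde is still masked, should give [(2S,3R)-2-[3,5-dimethoxy-4-(triisopropylsilyloxy)phenyl]-5-(1,3-dioxolan-2-yl)-7-methoxy-2,3-dihydro-1-benzofuran-3-yl]methanol F3. PPTS in wet acetone then frees (2S,3R)-2-[3,5-dimethoxy-4-(triisopropylsilyloxy)phenyl]-3-(hydroxymethyl)-7-methoxy-2,3-dihydro-1-benzofuran-5-carbaldehyde F4. Wittig olefination with Ph3P=CHCO2Et gives ethyl (E)-3-[(2S,3R)-2-[3,5-dimethoxy-4-(triisopropylsilyloxy)phenyl]-3-(hydroxymethyl)-7-methoxy-2,3-dihydro-1-benzofuran-5-yl]prop-2-enoate F5. i-Bu2AlH at −78 °C, where only the ethyl enoate has to be reduced, brings the route back to 13.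

Step 12. What may go wrong: cleavage or transesterification of the aryl esters by phenoxide during fluoride treatment, or opening of the dihydrofuran ring through a quinone methide once the ring B phenol is free. The fallback removes the silyl group before any ester is present and needs no phenol protection on the acid. It sets out from 13: Bu4NF/AcOH in THF should give (E)-3-[(2S,3R)-2-(4-hydroxy-3,5-dimethoxyphenyl)-3-(hydroxymethyl)-7-methoxy-2,3-dihydro-1-benzofuran-5-yl]prop-2-en-1-ol F6. Double Mitsunobu esterification of its two primary alcohols with unprotected 4-hydroxybenzoic acid 14 (PPh3, DIAD, THF, 0 °C) then arrives directly at 18. In that step the carboxylic acid, far more acidic than any phenol present, is the pronucleophile that reacts. Steps 10 and 11 are then not needed.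

**Further compounds**

F1 | step 6 | tert-butyl 2-[3,5-dimethoxy-4-(triisopropylsilyloxy)phenyl]-5-(1,3-dioxolan-2-yl)-7-methoxy-1-benzofuran-3-carboxylate | COc1cc(-c2oc3c(OC)cc(C4OCCO4)cc3c2C(=O)OC(C)(C)C)cc(OC)c1O[Si](C(C)C)(C(C)C)C(C)C
F2 | step 6 | tert-butyl (2R,3R)-2-[3,5-dimethoxy-4-(triisopropylsilyloxy)phenyl]-5-(1,3-dioxolan-2-yl)-7-methoxy-2,3-dihydro-1-benzofuran-3-carboxylate (enantiomer of 10) | COc1cc([C@@H]2Oc3c(OC)cc(C4OCCO4)cc3[C@H]2C(=O)OC(C)(C)C)cc(OC)c1O[Si](C(C)C)(C(C)C)C(C)C
F3 | step 9 | [(2S,3R)-2-[3,5-dimethoxy-4-(triisopropylsilyloxy)phenyl]-5-(1,3-dioxolan-2-yl)-7-methoxy-2,3-dihydro-1-benzofuran-3-yl]methanol | COc1cc([C@H]2Oc3c(OC)cc(C4OCCO4)cc3[C@@H]2CO)cc(OC)c1O[Si](C(C)C)(C(C)C)C(C)C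
F4 | step 9 | (2S,3R)-2-[3,5-dimethoxy-4-(triisopropylsilyloxy)phenyl]-3-(hydroxymethyl)-7-methoxy-2,3-dihydro-1-benzofuran-5-carbaldehyde | COc1cc([C@H]2Oc3c(OC)cc(C=O)cc3[C@@H]2CO)cc(OC)c1O[Si](C(C)C)(C(C)C)C(C)C
F5 | step 9 | ethyl (E)-3-[(2S,3R)-2-[3,5-dimethoxy-4-(triisopropylsilyloxy)phenyl]-3-(hydroxymethyl)-7-methoxy-2,3-dihydro-1-benzofuran-5-yl]prop-2-enoate | COc1cc([C@H]2Oc3c(OC)cc(/C=C/C(=O)OCC)cc3[C@@H]2CO)cc(OC)c1O[Si](C(C)C)(C(C)C)C(C)C
F6 | step 12 | (E)-3-[(2S,3R)-2-(4-hydroxy-3,5-dimethoxyphenyl)-3-(hydroxymethyl)-7-methoxy-2,3-dihydro-1-benzofuran-5-yl]prop-2-en-1-ol | COc1cc([C@H]2Oc3c(OC)cc(/C=C/CO)cc3[C@@H]2CO)cc(OC)c1O
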